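## The problem

Obtusane is a spiro[5.5]undecane whose spiro carbon C6 is quaternary and lies between the quaternary carbon C11 (two methyl groups) and C7, which carries the exocyclic methylene C14. Ring A is C6–C7–C8–C9–C10–C11 and ring B is C6–C1–C2–C3–C4–C5 (chamigrene numbering, kept for the same atoms in every intermediate). There are four stereocentres: C10 (secondary bromide, R), C6 (S), C2 (secondary chloride, S) and C3 (tertiary bromide bearing the C15 methyl, S). Only C10 can be set by a reagent acting on an acyclic precursor. It is too far from C6 to control it reliably, whereas C6, once set, fixes the shape of ring B and with it the face on which C2 and C3 are functionalised. The C10 bromide is neopentyl, so it cannot be made by substitution; it has to be installed through a bromonium ion while ring A is formed, and it must then survive every later base. The tertiary C3 bromide ionises and eliminates easily and the C7=C14 alkene adds acid, so the ring B halogens must come last and under neutral conditions; a plain Br–Cl addition would also put chlorine, not bromine, on C3. The hardest bond is the one that makes C6 quaternary beside C11. The enabling feature is that a quaternary C6 next to the alkylidene unit C7=C14 is the product pattern of a [3,3] shift: if C14 is reconnected to C3, ring B unfolds into a vinyl group on a fused bicyclic carbinol, and the enolate left between C2 and C3 is the handle for the C3 methyl group and both halogens.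

## Retrosynthesis

**C3–Br.** The tertiary bromide of obtusane 21 is cut first, back to chlorohydrin 20. The alternative of adding Br and Cl together is rejected because the electrophilic partner would be bromine and chloride would end up on C3. The forward step must replace a tertiary hydroxyl by bromide with retention and without free HBr; the neighbouring chlorine is expected to provide the retention.

**C2–Cl and C3–O.** Chlorohydrin 20 is cut to the trisubstituted alkene of 10-bromo-β-chamigrene 19. This removes two stereocentres at once. The forward reaction needs electrophilic chlorine to prefer the ring B alkene over the hindered exocyclic one, to choose the face anti to C7, and water to open at C3.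

**C3–C15.** The methyl group of 19 is cut to the enol triflate 18. A cross-coupling is preferred to methyl addition to a ketone, because a C3 ketone would make the two arms of ring B equivalent and erase C6 as a stereocentre.

**C1–C6 (key).** Triflate 18 is the trapped enolate of a [3,3] shift. In the retro direction C1–C6 is cut and C3–C14 is joined, which leads to the vinyl carbinol 16, a fused octalin whose ring C is C6–C5–C4–C3–C14–C7. Neighbouring cuts (C5–C6 by Michael addition or alkylation, C6–C7 by carbopalladation) all have to attack or form the neopentyl centre from outside; here the bond is made inside the molecule and is driven by enolate formation. The precursor has no vicinal quaternary carbons and only C10 plus the carbinol as stereocentres. The forward step has to reach a boat-like array and must prefer the [3,3] over the [1,3] path.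

**C3–vinyl.** Carbinol 16 comes from octalone 14 and vinylmagnesium bromide 15. The addition must be 1,2 and must not enolise; no facial control by C10 can be expected, so the epimers have to be separated.

**C7–C14.** Ring C of 14 is opened at C7–C14 to the alkenyl triflate methyl ketone 13. Against the alternative cut C4–C5 (enolate alkylation), this cut lets ring size alone decide which enolate reacts and delivers the β,γ-unsaturated ketone directly.

**C4–C5.** Ketone 13 is cut to allylic bromide 10 and the acetone unit of hydrazone 11. Bromide 10 follows by functional group changes from alcohol 9, enoate triflate 8 and the ring A keto ester 7.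

**C6–C11.** Ring A of 7 is opened between the enol carbon and the tertiary carbon, giving bromohydrin keto ester 6. The forward reaction is a bromonium cyclisation in which the C10–Br bond is already in place and is not broken.

**C10–Br, C8–C9.** Bromohydrin 6 is unmasked from dioxinone 5, which comes from epoxide 4 by bromide opening and from alkene 3 by asymmetric epoxidation. Alkene 3 is cut at C8–C9 to the commercial dioxinone 1 and prenyl bromide 2. The dioxinone is chosen over the free acetoacetate because a free β-keto ester would not survive the epoxidation or the alkoxide and epoxide stages.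

## Roads not taken

**Alternative 1:** Cut C8–C9 and C10–Br. The α-bromo-β-keto ester A1, whose ketone sits on the quaternary carbon of a ketal-protected cyclohexane that also carries a 2-methylbut-3-en-2-yl group, would undergo bromine atom-transfer radical cyclisation (CuBr with a chiral ligand) in the 6-endo mode to the spirocyclic bromo keto ester A2.
- Merits: ring A and the neopentyl C–Br bond arise in one step without any substitution, and ring B is carried as a symmetric ketal, so no spiro stereocentre has to be handled at that stage. It also avoids an unselective carbonyl addition, and in that respect it is better than the chosen plan.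
- Weak points: the absolute configuration at C10 would depend on bromine transfer to a free secondary radical, which a chiral metal halide controls poorly. A1 already contains the C6/C11 quaternary pair, so the hard bond is only moved to an earlier acylation. After the cyclisation the ester must be removed, a ketone flanked by two quaternary carbons must be methylenated, and C6 must still be made stereogenic by telling the two arms of ring B apart.
- Comparison: the chosen plan sets against it a C10 configuration that comes from a reliable epoxidation and an SN2 opening, and an exocyclic methylene that the rearrangement delivers without a separate olefination.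

**Alternative 2:** Cut C5–C6 and C1=C2. The extended enolate of bromo-β-cyclocitral A3 would add through C6 to methyl vinyl ketone, and aldol condensation would close ring B as the enone A4.
- Merits: it is short and uses the same ring A building block (A3 is two steps from alcohol 9). The axial methyl group on C11 should steer the acceptor to the face that gives the right C6 configuration. Conjugate reduction of A4 with enolate triflation would reach triflate 18 in fewer steps than the chosen route and without a separation of epimers. In step count and in stereocontrol at C6 this road is the better one on paper.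
- Weak points: the Michael addition is intermolecular and has to form the C6–C11 quaternary pair at the hindered α-carbon of a dienolate. γ-Attack through C14, 1,2-addition, polymerisation of the enone and deformylation of the α-quaternary aldehyde are the expected diversions.
- Comparison: the chosen plan sets against it an intramolecular C–C bond formation at C6 that does not depend on an external electrophile reaching the neopentyl centre, and an enolate that is regiodefined as formed. Because its chemistry is known, alternative 2 is kept as the fallback for the key step.

**Alternative 3:** Cut C6–C7. The alkenyl triflate A5, tethered through C8–C9–C10(Br)–C11 to the β-carbon of a cyclohexenone, would undergo oxidative addition, 6-exo carbopalladation of the enone and formate reduction of the palladium enolate (Pd(OAc)2, PPh3, HCO2Na) to the spiro ketone A6.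
- Merits: the quaternary centre is formed intramolecularly, the methylene group is in place from the start, and the bromine-bearing tether could relay C10 to C6 through a chair-like transition state.
- Weak points: A5 needs the neopentyl C10 bromide in an open chain, where no bromonium cyclisation is available to install it. The quaternary C11 must be attached to the enone beforehand. A6 carries its ketone at C2, so several further steps are needed to reach the C2=C3 alkene of 19.
- Comparison: the ring-forming step is well precedented and in that respect safer than the key step chosen here. The chosen plan sets against it a secure origin of the C10–Br bond and an oxygen function at C3, where the methyl group has to go.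

Key step: step 12

Remark on the chemistry: ring B of the spiro compounds is assumed to adopt the half-chair or chair in which C7 is axial and the more demanding C11 is equatorial; the facial arguments of steps 14 and 15 rest on this.

## Route

Step 1
Reactants: 1 2,2,6-trimethyl-4H-1,3-dioxin-4-one; 2 prenyl bromide (1-bromo-3-methylbut-2-ene)
Product: 3 2,2-dimethyl-6-(4-methylpent-3-en-1-yl)-4H-1,3-dioxin-4-one
Conditions: LiN(i-Pr)2, THF, −78 °C; DMPU; then 2, −78 to −20 °C
Reagents that add atoms: none
Why: γ-Alkylation of the lithium dienolate of a 1,3-dioxin-4-one with an allylic bromide forms C8–C9; the dioxinone carries the later β-keto ester in a form with no acidic methylene and no ketone, so it survives the basic epoxidation and the bromide opening that follow.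

Step 2
Reactants: 3 2,2-dimethyl-6-(4-methylpent-3-en-1-yl)-4H-1,3-dioxin-4-one
Product: 4 6-{2-[(2S)-3,3-dimethyloxiran-2-yl]ethyl}-2,2-dimethyl-4H-1,3-dioxin-4-one
Conditions: L-fructose-derived Shi ketone (1,2:4,5-di-O-isopropylidene-L-erythro-2,3-hexodiulo-2,6-pyranose, 30 mol %), KHSO5 (as 2KHSO5·KHSO4·K2SO4), K2CO3, Bu4NHSO4, MeCN–CH2(OMe)2–aq. buffer pH 10.5, 0 °C
Reagents that add atoms: potassium peroxymonosulfate, [K+].[O-]S(=O)(=O)OO
Why: Shi epoxidation; the chiral dioxirane attacks the electron-rich trisubstituted alkene through the spiro transition state and should give the (S)-epoxide, while the push-pull alkene of the dioxinone is too electron-poor to compete. This step sets the absolute configuration of the whole synthesis.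

Step 3
Reactants: 4 6-{2-[(2S)-3,3-dimethyloxiran-2-yl]ethyl}-2,2-dimethyl-4H-1,3-dioxin-4-one
Product: 5 6-[(3R)-3-bromo-4-hydroxy-4-methylpentyl]-2,2-dimethyl-4H-1,3-dioxin-4-one
Conditions: Li2NiBr4, THF, 0 °C to rt
Reagents that add atoms: dilithium tetrabromonickelate, [Li+].[Li+].Br[Ni-2](Br)(Br)Br
Why: Epoxide opening by soft bromide, an SN2 attack at the less substituted oxirane carbon with inversion; it turns the (S)-epoxide into the (R)-bromide that becomes C10 and leaves the tertiary alcohol as the later leaving group.

Step 4
Reactants: 5 6-[(3R)-3-bromo-4-hydroxy-4-methylpentyl]-2,2-dimethyl-4H-1,3-dioxin-4-one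
Product: 6 methyl (6R)-6-bromo-7-hydroxy-7-methyl-3-oxooctanoate
Conditions: MeOH, PhMe, 110 °C, sealed tube
Reagents that add atoms: methanol, CO
Why: Thermal retro-[4+2] cleavage of the dioxinone to an acylketene and acetone, and capture of the ketene by methanol; the unmasking is neutral and should not touch the bromohydrin.

Step 5
Reactants: 6 methyl (6R)-6-bromo-7-hydroxy-7-methyl-3-oxooctanoate
Product: 7 methyl (3R)-3-bromo-2,2-dimethyl-6-oxocyclohexane-1-carboxylate (keto/enol mixture, C1 not defined)
Conditions: SnCl4, CH2Cl2, −78 to −20 °C
Reagents that add atoms: none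
Why: Ionisation of the tertiary alcohol is assisted by the neighbouring bromine, and the resulting bromonium ion is opened at its tertiary carbon by the tin-chelated enol in a 6-endo closure (enantiospecific bromonium cyclisation). The C10–Br bond is never broken, so C10 stays R; any O-cyclised enol ether should revert and funnel to the C-alkylated ketone under the Lewis acid.

Step 6
Reactants: 7 methyl (3R)-3-bromo-2,2-dimethyl-6-oxocyclohexane-1-carboxylate
Product: 8 methyl (5R)-5-bromo-6,6-dimethyl-2-{[(trifluoromethyl)sulfonyl]oxy}cyclohex-1-ene-1-carboxylate
Conditions: Tf2O, i-Pr2NEt, CH2Cl2, −78 to 0 °C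
Reagents that add atoms: trifluoromethanesulfonic anhydride, O=S(=O)(OS(=O)(=O)C(F)(F)F)C(F)(F)F
Why: Enol triflate formation of a β-keto ester; only the enol conjugated with the ester exists, which fixes the later tetrasubstituted C6=C7 alkene.

Step 7
Reactants: 8 methyl (5R)-5-bromo-6,6-dimethyl-2-{[(trifluoromethyl)sulfonyl]oxy}cyclohex-1-ene-1-carboxylate
Product: 9 (4R)-4-bromo-2-(hydroxymethyl)-3,3-dimethylcyclohex-1-en-1-yl trifluoromethanesulfonate
Conditions: i-Bu2AlH (2.5 equiv), CH2Cl2, −78 to −40 °C
Reagents that add atoms: none
Why: 1,2-Reduction of the enoate to the allylic alcohol; alkenyl triflates and the secondary bromide are inert to i-Bu2AlH at low temperature.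

Step 8
Reactants: 9 (4R)-4-bromo-2-(hydroxymethyl)-3,3-dimethylcyclohex-1-en-1-yl trifluoromethanesulfonate
Product: 10 (4R)-4-bromo-2-(bromomethyl)-3,3-dimethylcyclohex-1-en-1-yl trifluoromethanesulfonate
Conditions: CBr4, PPh3, CH2Cl2, 0 °C
Reagents that add atoms: tetrabromomethane, BrC(Br)(Br)Br
Why: Appel reaction of a primary allylic alcohol under neutral conditions gives the allylic bromide at C5 without disturbing the alkenyl triflate.

Step 9
Reactants: 10 (4R)-4-bromo-2-(bromomethyl)-3,3-dimethylcyclohex-1-en-1-yl trifluoromethanesulfonate; 11 acetone N,N-dimethylhydrazone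
Product: 13 (4R)-4-bromo-3,3-dimethyl-2-(3-oxobutyl)cyclohex-1-en-1-yl trifluoromethanesulfonate, via dimethylhydrazone 12 (not isolated)
Conditions: 11, LiN(i-Pr)2, THF, 0 °C; then 10, −78 °C; then aq. oxalic acid, Et2O, rt
Reagents that add atoms: water, O
Why: Alkylation of the lithiated hydrazone, an acetone enolate equivalent that is monoalkylated at the methyl group, with the reactive allylic bromide forms C4–C5; mild acid hydrolysis then releases the methyl ketone.

Step 10
Reactants: 13 (4R)-4-bromo-3,3-dimethyl-2-(3-oxobutyl)cyclohex-1-en-1-yl trifluoromethanesulfonate
Product: 14 (6R)-6-bromo-5,5-dimethyl-3,4,5,6,7,8-hexahydronaphthalen-2(1H)-one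
Conditions: Pd2(dba)3 (2.5 mol %), Xantphos (6 mol %), NaOt-Bu (2.2 equiv), THF, 40 °C; AcOH quench at −78 °C
Reagents that add atoms: none
Why: Palladium-catalysed intramolecular α-alkenylation of a ketone enolate with an alkenyl triflate forms C14–C7 and ring C. Only the methyl-side enolate can close a six-membered ring, so the regiochemistry is enforced; the product is by construction the β,γ-unsaturated ketone and is kept deconjugated by kinetic protonation of its dienolate.

Step 11
Reactants: 14 (6R)-6-bromo-5,5-dimethyl-3,4,5,6,7,8-hexahydronaphthalen-2(1H)-one; 15 vinylmagnesium bromide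
Product: 16 (2S,6R)-6-bromo-2-ethenyl-5,5-dimethyl-1,2,3,4,5,6,7,8-octahydronaphthalen-2-ol
Conditions: 15, anhydrous CeCl3, THF, −78 °C; separation of the C2 epimers by chromatography
Reagents that add atoms: none
Why: 1,2-Addition of the weakly basic vinylcerium reagent, which should not enolise the doubly activated C14 methylene. C10 is too remote to bias the carbonyl faces, so both C2 epimers are expected in similar amounts, and the (2S,6R) epimer (vinyl syn to bromine) is taken on after separation.

Step 12
Reactants: 16 (2S,6R)-6-bromo-2-ethenyl-5,5-dimethyl-1,2,3,4,5,6,7,8-octahydronaphthalen-2-ol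
Product: 18 (6S,10R)-10-bromo-11,11-dimethyl-7-methylidenespiro[5.5]undec-2-en-3-yl trifluoromethanesulfonate (10-bromochamigra-2,7(14)-dien-3-yl triflate), via potassium enolate 17 (not isolated)
Conditions: KH, 18-crown-6, THF, 0 to 66 °C; then −78 °C, PhNTf2
Reagents that add atoms: N-phenylbis(trifluoromethanesulfonimide), O=S(=O)(N(c1ccccc1)S(=O)(=O)C(F)(F)F)C(F)(F)F
Why: Proposed new method: the potassium alkoxide, freed from its counter-ion by 18-crown-6, weakens the C3–C14 bond, and the 1,5-diene C1=C2–C3–C14–C7=C6 is expected to undergo a [3,3] shift in which the axial vinyl terminus C1 reaches across ring C to C6 while C3–C14 breaks, giving enolate 17, which PhNTf2 traps on oxygen. The closest known reaction type is the anionic oxy-Cope rearrangement (KH, 18-crown-6) with in situ enolate triflation, established for 1,5-dien-3-olates that reach chair or boat arrays and, as a shift through this same boat, for the thermal degenerate rearrangement of 4-vinylcyclohexene, but not shown for the alkoxide of a 1-vinylcyclohex-3-enol that must build a spiro quaternary carbon. Ring B (C6–C1–C2–C3–C4–C5) closes by transannular bonding of C1 to C6 through a boat, bicyclo[2.2.2]octane-like array enforced by ring C, which opens in the same event and releases C14 as the exocyclic methylene. The one new stereocentre, C6, is controlled by the carbinol carbon C3: the shift is suprafacial on the C6=C7 alkene, so C1 arrives on the face that carries the vinyl group, which is the face of the C10 bromine, and this gives 6S. The step needs the [3,3] path to win over the [1,3] shift (C1 to C14, ring expansion to a cyclooctenone) and over fragmentation to an allyl anion and an enone; the gain of a six-membered ring and of an enolate, and a temperature kept as low as the boat allows, are what favour it. The enolate regiochemistry needs no selectivity, because the shift itself delivers the C2=C3 enolate and no proton source is present before triflation.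

Step 13
Reactants: 18 (6S,10R)-10-bromo-11,11-dimethyl-7-methylidenespiro[5.5]undec-2-en-3-yl trifluoromethanesulfonate
Product: 19 (6S,10R)-10-bromo-3,11,11-trimethyl-7-methylidenespiro[5.5]undec-2-ene (10-bromo-β-chamigrene)
Conditions: MeZnCl, Pd(PPh3)4 (5 mol %), THF, 50 °C
Reagents that add atoms: methylzinc chloride, C[Zn]Cl
Why: Negishi coupling of the alkenyl triflate under zerovalent palladium; an unactivated secondary alkyl bromide does not undergo oxidative addition under these conditions, and the methyl group fixes the C2=C3 alkene exactly where the enolate was.

Step 14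
Reactants: 19 (6S,10R)-10-bromo-3,11,11-trimethyl-7-methylidenespiro[5.5]undec-2-ene
Product: 20 (2S,3S,6S,10R)-10-bromo-2-chloro-3,11,11-trimethyl-7-methylidenespiro[5.5]undecan-3-ol
Conditions: N-chlorosuccinimide, acetone–H2O (4:1), 0 °C to rt
Reagents that add atoms: N-chlorosuccinimide, ClN1C(=O)CCC1=O; water, O
Why: Chlorohydrin formation; electrophilic chlorine should attack the more electron-rich trisubstituted alkene on the face of ring B opposite to the axial C7, whose methylene group covers the other face near C1 and C2. Water opens the chloronium ion anti at the tertiary carbon C3, which sets 2S and 3S.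

Step 15
Reactants: 20 (2S,3S,6S,10R)-10-bromo-2-chloro-3,11,11-trimethyl-7-methylidenespiro[5.5]undecan-3-ol
Product: 21 obtusane, (2S,3S,6S,10R)-3,10-dibromo-2-chloro-3,11,11-trimethyl-7-methylidenespiro[5.5]undecane
Conditions: 1-bromo-N,N,2-trimethylprop-1-en-1-amine, CH2Cl2, 0 °C to rt
Reagents that add atoms: 1-bromo-N,N,2-trimethylprop-1-en-1-amine, CC(C)=C(Br)N(C)C
Why: Conversion of a tertiary alcohol into the bromide under neutral conditions with an α-bromo enamine; loss of the activated oxygen is expected to return the same chloronium ion that water opened in step 14, so bromide enters C3 anti to chlorine and C3 is substituted with retention. The acid-sensitive exocyclic alkene never meets free HBr.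

## Compound list

1 | 2,2,6-trimethyl-4H-1,3-dioxin-4-one | CC1=CC(=O)OC(C)(C)O1 | starting material
2 | prenyl bromide (1-bromo-3-methylbut-2-ene) | CC(C)=CCBr | starting material
3 | 2,2-dimethyl-6-(4-methylpent-3-en-1-yl)-4H-1,3-dioxin-4-one | CC(C)=CCCC1=CC(=O)OC(C)(C)O1 | intermediate
4 | 6-{2-[(2S)-3,3-dimethyloxiran-2-yl]ethyl}-2,2-dimethyl-4H-1,3-dioxin-4-one | O=C1C=C(CC[C@@H]2OC2(C)C)OC(C)(C)O1 | intermediate
5 | 6-[(3R)-3-bromo-4-hydroxy-4-methylpentyl]-2,2-dimethyl-4H-1,3-dioxin-4-one | O=C1C=C(CC[C@@H](Br)C(C)(C)O)OC(C)(C)O1 | intermediate
6 | methyl (6R)-6-bromo-7-hydroxy-7-methyl-3-oxooctanoate | COC(=O)CC(=O)CC[C@@H](Br)C(C)(C)O | intermediate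
7 | methyl (3R)-3-bromo-2,2-dimethyl-6-oxocyclohexane-1-carboxylate | COC(=O)C1C(=O)CC[C@@H](Br)C1(C)C | intermediate
8 | methyl (5R)-5-bromo-6,6-dimethyl-2-{[(trifluoromethyl)sulfonyl]oxy}cyclohex-1-ene-1-carboxylate | COC(=O)C1=C(OS(=O)(=O)C(F)(F)F)CC[C@@H](Br)C1(C)C | intermediate
9 | (4R)-4-bromo-2-(hydroxymethyl)-3,3-dimethylcyclohex-1-en-1-yl trifluoromethanesulfonate | OCC1=C(OS(=O)(=O)C(F)(F)F)CC[C@@H](Br)C1(C)C | intermediate
10 | (4R)-4-bromo-2-(bromomethyl)-3,3-dimethylcyclohex-1-en-1-yl trifluoromethanesulfonate | BrCC1=C(OS(=O)(=O)C(F)(F)F)CC[C@@H](Br)C1(C)C | intermediate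
11 | acetone N,N-dimethylhydrazone | CC(C)=NN(C)C | starting material
12 | (4R)-4-bromo-2-[3-(2,2-dimethylhydrazinylidene)butyl]-3,3-dimethylcyclohex-1-en-1-yl trifluoromethanesulfonate | CC(CCC1=C(OS(=O)(=O)C(F)(F)F)CC[C@@H](Br)C1(C)C)=NN(C)C | intermediate (not isolated)
13 | (4R)-4-bromo-3,3-dimethyl-2-(3-oxobutyl)cyclohex-1-en-1-yl trifluoromethanesulfonate | CC(=O)CCC1=C(OS(=O)(=O)C(F)(F)F)CC[C@@H](Br)C1(C)C | intermediate
14 | (6R)-6-bromo-5,5-dimethyl-3,4,5,6,7,8-hexahydronaphthalen-2(1H)-one | O=C1CCC2=C(C1)CC[C@@H](Br)C2(C)C | intermediate
15 | vinylmagnesium bromide | C=C[Mg]Br | starting material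
16 | (2S,6R)-6-bromo-2-ethenyl-5,5-dimethyl-1,2,3,4,5,6,7,8-octahydronaphthalen-2-ol | C=C[C@]1(O)CCC2=C(C1)CC[C@@H](Br)C2(C)C | intermediate
17 | potassium (6S,10R)-10-bromo-11,11-dimethyl-7-methylidenespiro[5.5]undec-2-en-3-olate | C=C1CC[C@@H](Br)C(C)(C)[C@]12CCC([O-])=CC2.[K+] | intermediate (not isolated)
18 | (6S,10R)-10-bromo-11,11-dimethyl-7-methylidenespiro[5.5]undec-2-en-3-yl trifluoromethanesulfonate | C=C1CC[C@@H](Br)C(C)(C)[C@]12CCC(OS(=O)(=O)C(F)(F)F)=CC2 | intermediate
19 | (6S,10R)-10-bromo-3,11,11-trimethyl-7-methylidenespiro[5.5]undec-2-ene (10-bromo-β-chamigrene) | C=C1CC[C@@H](Br)C(C)(C)[C@]12CCC(C)=CC2 | intermediate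
20 | (2S,3S,6S,10R)-10-bromo-2-chloro-3,11,11-trimethyl-7-methylidenespiro[5.5]undecan-3-ol | C=C1CC[C@@H](Br)C(C)(C)[C@]12CC[C@](C)(O)[C@@H](Cl)C2 | intermediate
21 | obtusane, (2S,3S,6S,10R)-3,10-dibromo-2-chloro-3,11,11-trimethyl-7-methylidenespiro[5.5]undecane | C=C1CC[C@@H](Br)C(C)(C)[C@]12CC[C@](C)(Br)[C@@H](Cl)C2 | target

## Step count and least certain steps

Total: 15 steps. Longest linear sequence: 15 steps (the route is linear from 1).

**Step 12 (key step, proposed new method).** The most likely failure is that the alkoxide does not take the boat [3,3] path at all. Bond formation at the fully substituted C6 next to C11 is slow, so the [1,3] shift to the ring-expanded ketone or fragmentation into an allyl anion and an enone may take over, and at the temperature needed the naked alkoxide may also eliminate HBr from C9/C10.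
Fallback (known chemistry, from 9 back to 18): Negishi methylation of 9 (MeZnCl, Pd(PPh3)4) would give [(5R)-5-bromo-2,6,6-trimethylcyclohex-1-en-1-yl]methanol F1. Oxidation with MnO2 would give (5R)-5-bromo-2,6,6-trimethylcyclohex-1-ene-1-carbaldehyde F2 (the aldehyde A3 of alternative 2). Deconjugative Michael addition of its potassium dienolate (KOt-Bu, THF) to methyl vinyl ketone, followed by aldol condensation, would give (6S,10R)-10-bromo-11,11-dimethyl-7-methylidenespiro[5.5]undec-1-en-3-one F3 (the enone A4). 1,4-Reduction with LiBH(s-Bu)3 and trapping of the resulting C2=C3 enolate with PhNTf2 then returns to the route at 18.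

**Step 11.** The vinyl addition is expected to show poor facial selectivity because C10 is remote, and the two epimeric carbinols may not separate well; half of the material is then on the wrong side.
Fallback (from 14 back to 18): the addition would be run without separation, giving 16 together with its epimer (2R,6R)-6-bromo-2-ethenyl-5,5-dimethyl-1,2,3,4,5,6,7,8-octahydronaphthalen-2-ol F4. The mixture would be rearranged as in step 12 but quenched with aqueous NH4Cl, so that both epimers converge on the single ketone (10R)-10-bromo-11,11-dimethyl-7-methylidenespiro[5.5]undecan-3-one F5, in which C6 is not yet a stereocentre. Enolisation of F5 with a chiral lithium amide (lithium bis[(R)-1-phenylethyl]amide or its enantiomer, LiCl, THF, −100 °C; asymmetric deprotonation of a 4,4-disubstituted cyclohexanone) and triflation with PhNTf2 would then choose between the two arms of ring B under reagent control and return to the route at 18.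

**Step 15.** Ionisation may give an open tertiary cation instead of the chloronium ion. That would lead to loss of configuration at C3, elimination toward C4 or C15, or capture of the cation by the C7=C14 alkene across the ring.
Fallback (from 19 back to 21): epoxidation of 19 with mCPBA on the open face would give (2S,3R,6S,10R)-10-bromo-2,3-epoxy-3,11,11-trimethyl-7-methylidenespiro[5.5]undecane F6. Opening at the tertiary carbon with one equivalent of HBr in Et2O at −78 °C (inversion at C3) would give (2S,3S,6S,10R)-3,10-dibromo-3,11,11-trimethyl-7-methylidenespiro[5.5]undecan-2-ol F7, so that the C3–Br bond comes from a stereospecific displacement and not from a cation. The C2 hydroxyl would then be replaced by chlorine with retention through its chlorosulfite (SOCl2, dioxane, internal return), which returns to the route at 21.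

**Step 5.** The ketone oxygen may capture the bromonium ion (O-cyclisation), the cation may lose a proton to an allylic bromide, and reversible opening of the bromonium ion may erode the enantiomeric purity.
Fallback (from 5 back to 7): cyclisation would be run before unmasking. Ionisation of 5 with BF3·OEt2 in (CF3)2CHOH lets the enol-ether carbon of the dioxinone, which has no free ketone oxygen, capture the bromonium ion to give (6R)-6-bromo-2,2,5,5-tetramethyl-5,6,7,8-tetrahydro-4H-1,3-benzodioxin-4-one F8. Methanolysis of F8 (MeOH, PhMe, 110 °C) returns to the route at 7.

**Step 10.** The alkoxide base may eliminate HBr from the secondary bromide or cleave the triflate at sulfur before the palladium cycle turns over, and the β,γ-unsaturated ketone may slip into conjugation.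
Fallback (from 9 back to 14): acetonylation of the alkenyl triflate of 9 with isopropenyl acetate and Bu3SnOMe under PdCl2[P(o-tol)3]2 would give 1-[(4R)-4-bromo-2-(hydroxymethyl)-3,3-dimethylcyclohex-1-en-1-yl]propan-2-one F9. Appel bromination would give 1-[(4R)-4-bromo-2-(bromomethyl)-3,3-dimethylcyclohex-1-en-1-yl]propan-2-one F10. Kinetic enolisation of the methyl group with LiN(i-Pr)2 at −78 °C and intramolecular alkylation by the allylic bromide (C4–C5 bond) returns to the route at 14.

## Further compounds

F1 | step 12 | [(5R)-5-bromo-2,6,6-trimethylcyclohex-1-en-1-yl]methanol | OCC1=C(C)CC[C@@H](Br)C1(C)C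
F2 | step 12 | (5R)-5-bromo-2,6,6-trimethylcyclohex-1-ene-1-carbaldehyde | O=CC1=C(C)CC[C@@H](Br)C1(C)C
F3 | step 12 | (6S,10R)-10-bromo-11,11-dimethyl-7-methylidenespiro[5.5]undec-1-en-3-one | C=C1CC[C@@H](Br)C(C)(C)[C@]12CCC(=O)C=C2
F4 | step 11 | (2R,6R)-6-bromo-2-ethenyl-5,5-dimethyl-1,2,3,4,5,6,7,8-octahydronaphthalen-2-ol | C=C[C@@]1(O)CCC2=C(C1)CC[C@@H](Br)C2(C)C
F5 | step 11 | (10R)-10-bromo-11,11-dimethyl-7-methylidenespiro[5.5]undecan-3-one | C=C1CC[C@@H](Br)C(C)(C)C12CCC(=O)CC2
F6 | step 15 | (2S,3R,6S,10R)-10-bromo-2,3-epoxy-3,11,11-trimethyl-7-methylidenespiro[5.5]undecane | C=C1CC[C@@H](Br)C(C)(C)[C@]12CC[C@@]3(C)O[C@H]3C2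
F7 | step 15 | (2S,3S,6S,10R)-3,10-dibromo-3,11,11-trimethyl-7-methylidenespiro[5.5]undecan-2-ol | C=C1CC[C@@H](Br)C(C)(C)[C@]12CC[C@](C)(Br)[C@@H](O)C2
F8 | step 5 | (6R)-6-bromo-2,2,5,5-tetramethyl-5,6,7,8-tetrahydro-4H-1,3-benzodioxin-4-one | CC1(C)OC(=O)C2=C(CC[C@@H](Br)C2(C)C)O1
F9 | step 10 | 1-[(4R)-4-bromo-2-(hydroxymethyl)-3,3-dimethylcyclohex-1-en-1-yl]propan-2-one | OCC1=C(CC(C)=O)CC[C@@H](Br)C1(C)C
F10 | step 10 | 1-[(4R)-4-bromo-2-(bromomethyl)-3,3-dimethylcyclohex-1-en-1-yl]propan-2-one | BrCC1=C(CC(C)=O)CC[C@@H](Br)C1(C)C
A1 | alternative 1 | ethyl 2-bromo-3-[8-(2-methylbut-3-en-2-yl)-1,4-dioxaspiro[4.5]decan-8-yl]-3-oxopropanoate | CCOC(=O)C(Br)C(=O)C1(C(C)(C)C=C)CCC2(CC1)OCCO2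
A2 | alternative 1 | ethyl 10-bromo-3,3-(ethane-1,2-diyldioxy)-11,11-dimethyl-7-oxospiro[5.5]undecane-8-carboxylate (ester and bromine cis) | O=C1[C@@H](C(=O)OCC)C[C@@H](Br)C(C)(C)C12CCC3(CC2)OCCO3
A3 | alternative 2 | (5R)-5-bromo-2,6,6-trimethylcyclohex-1-ene-1-carbaldehyde | O=CC1=C(C)CC[C@@H](Br)C1(C)C
A4 | alternative 2 | 10-bromochamigra-1,7(14)-dien-3-one | C=C1CC[C@@H](Br)C(C)(C)[C@]12CCC(=O)C=C2
A5 | alternative 3 | (5R)-5-bromo-6-methyl-6-(3-oxocyclohex-1-en-1-yl)hept-1-en-2-yl trifluoromethanesulfonate | C=C(OS(=O)(=O)C(F)(F)F)CC[C@@H](Br)C(C)(C)C1=CC(=O)CCC1
A6 | alternative 3 | 10-bromochamigr-7(14)-en-2-one | C=C1CC[C@@H](Br)C(C)(C)[C@]12CCCC(=O)C2
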